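## Retrosynthetic overview

1. The target is reached by global desilylation of a bis-silyl ether, whose prenyl group comes from Stille coupling of a 5'-bromo cis-isoflavan-4-ol.
2. Ring C (the pyran) is the only ring built and is closed last, at C4–C4a, by an intramolecular Nozaki–Hiyama–Kishi addition of a ring A aryl iodide to an α-aryl aldehyde; C3 dictates the C4 configuration. Rings A and B are bought as arenes.
3. The O1–C2 bond comes from Mitsunobu etherification of a primary alcohol with a ring A iodophenol; the C4 aldehyde comes from cleavage of an (E)-propenyl group.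
4. Key step: the C1'–C3 bond and the C3 stereocentre are formed by an aromatic Claisen [3,3] rearrangement of a ring B aryl (S,E)-allylic ether with 1,3-chirality transfer.
5. That ether comes from methyl (R)-lactate and a ring B bromophenol (Mitsunobu inversion), followed by a two-carbon homologation.

Assumption: methyl (R)-lactate (the D-lactate ester) is the only chiral material bought; the target is the (3R,4R), 3,4-cis isoflavan-4-ol encoded by the SMILES.

Abbreviations: TIPS = triisopropylsilyl; TBS = tert-butyldimethylsilyl; DIAD = diisopropyl azodicarboxylate; NBS = N-bromosuccinimide; NMO = N-methylmorpholine N-oxide; fod = 6,6,7,7,8,8,8-heptafluoro-2,2-dimethyloctane-3,5-dionate.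

## Route

Step 1
Reactants: 1 resorcinol
Product: 2 3-[(triisopropylsilyl)oxy]phenol
Conditions: TIPSCl (1 equiv), resorcinol (3 equiv), imidazole, DMF, 0 °C → rt
Reagents that add atoms: triisopropylsilyl chloride, CC(C)[Si](Cl)(C(C)C)C(C)C
Why: Statistical monosilylation (silyl ether formation) of a cheap symmetric diol used in excess gives the mono-ether, whose bulky silyl group later shields the ring carbon between the two oxygens.

Step 2
Reactants: 2 3-[(triisopropylsilyl)oxy]phenol
Product: 3 4-bromo-3-[(triisopropylsilyl)oxy]phenol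
Conditions: NBS (1.0 equiv), MeCN, −20 → 0 °C
Reagents that add atoms: N-bromosuccinimide, O=C1CCC(=O)N1Br
Why: Electrophilic aromatic bromination in a polar solvent is directed by the free hydroxyl mainly to its para position; the minor 6-bromo isomer is removed by chromatography.

Step 3
Reactants: 3 4-bromo-3-[(triisopropylsilyl)oxy]phenol; 4 methyl (R)-lactate
Product: 5 methyl (2S)-2-{4-bromo-3-[(triisopropylsilyl)oxy]phenoxy}propanoate
Conditions: PPh3, DIAD, THF, 0 °C → rt
Reagents that add atoms: none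
Why: Mitsunobu etherification, in which the phenol displaces the activated lactate hydroxyl by SN2 with clean inversion, so the bought (R) centre becomes the (S) aryl ether.

Step 4
Reactants: 5 methyl (2S)-2-{4-bromo-3-[(triisopropylsilyl)oxy]phenoxy}propanoate
Product: 7 ethyl (2E,4S)-4-{4-bromo-3-[(triisopropylsilyl)oxy]phenoxy}pent-2-enoate, via (2S)-2-aryloxypropanal 6 (not isolated)
Conditions: i-Bu2AlH (1.05 equiv), CH2Cl2, −78 °C; then NaH/(EtO)2P(O)CH2CO2Et (premixed in THF), −78 °C → rt
Reagents that add atoms: triethyl phosphonoacetate, CCOC(=O)CP(=O)(OCC)OCC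
Why: Half-reduction to the aluminium hemiacetal and in situ Horner–Wadsworth–Emmons olefination give the (E)-enoate without isolating the epimerisable α-aryloxy aldehyde; the stereocentre is untouched and the trace (Z) isomer, which would lead to the wrong C3 configuration, is removed here.

Step 5
Reactants: 7 ethyl (2E,4S)-4-{4-bromo-3-[(triisopropylsilyl)oxy]phenoxy}pent-2-enoate
Product: 8 (2E,4S)-4-{4-bromo-3-[(triisopropylsilyl)oxy]phenoxy}pent-2-en-1-ol
Conditions: i-Bu2AlH (2.5 equiv), CH2Cl2, −78 → −40 °C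
Reagents that add atoms: none
Why: 1,2-Reduction of the enoate by the aluminium hydride gives the (E)-allylic alcohol without touching the stereocentre, the aryl bromide or the silyl ether.

Step 6
Reactants: 8 (2E,4S)-4-{4-bromo-3-[(triisopropylsilyl)oxy]phenoxy}pent-2-en-1-ol
Product: 9 4-bromo-2-[(2R,3E)-1-hydroxypent-3-en-2-yl]-5-[(triisopropylsilyl)oxy]phenol
Conditions: Eu(fod)3 (10 mol%), CHCl3, 60 °C
Reagents that add atoms: none
Why: Lewis-acid-catalysed aromatic Claisen ([3,3]-sigmatropic) rearrangement through a chair transition state with the methyl group pseudo-equatorial forms the new C–C bond suprafacially at the unhindered ortho carbon para to the silyloxy group, so the (S) C–O centre is traded for the (R) benzylic centre (future C3) bearing an (E)-propenyl group.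

Step 7
Reactants: 9 4-bromo-2-[(2R,3E)-1-hydroxypent-3-en-2-yl]-5-[(triisopropylsilyl)oxy]phenol
Product: 10 (2R,3E)-2-{5-bromo-2-methoxy-4-[(triisopropylsilyl)oxy]phenyl}pent-3-en-1-ol
Conditions: MeI, K2CO3, acetone, 40 °C
Reagents that add atoms: iodomethane, CI
Why: Williamson O-methylation, in which only the phenol is deprotonated by K2CO3, installs the 2'-methoxy group and leaves the primary alcohol free.

Step 8
Reactants: 11 5-methoxyresorcinol
Product: 12 2-iodo-5-methoxybenzene-1,3-diol
Conditions: I2 (1.05 equiv), NaHCO3, THF/H2O, 0 °C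
Reagents that add atoms: iodine, II
Why: Electrophilic aromatic iodination of the phenoxide under aqueous bicarbonate goes to the carbon flanked by both hydroxyls, as it does for resorcinol itself, giving the symmetric 2-iodo diol.

Step 9
Reactants: 12 2-iodo-5-methoxybenzene-1,3-diol
Product: 13 3-[(tert-butyldimethylsilyl)oxy]-2-iodo-5-methoxyphenol
Conditions: TBSCl (1.0 equiv), imidazole, CH2Cl2/DMF, 0 °C
Reagents that add atoms: tert-butyldimethylsilyl chloride, CC(C)(C)[Si](C)(C)Cl
Why: Statistical monosilylation (silyl ether formation) of the symmetric diol leaves one phenol for etherification and masks the future 5-hydroxyl; recovered diol and bis-ether are recycled.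

Step 10
Reactants: 10 (2R,3E)-2-{5-bromo-2-methoxy-4-[(triisopropylsilyl)oxy]phenyl}pent-3-en-1-ol; 13 3-[(tert-butyldimethylsilyl)oxy]-2-iodo-5-methoxyphenol
Product: 14 1-{[(2R,3E)-2-{5-bromo-2-methoxy-4-[(triisopropylsilyl)oxy]phenyl}pent-3-en-1-yl]oxy}-3-[(tert-butyldimethylsilyl)oxy]-2-iodo-5-methoxybenzene
Conditions: PPh3, DIAD, toluene, 0 °C → rt
Reagents that add atoms: none
Why: Mitsunobu etherification of the primary alcohol with the iodophenol forms the O1–C2 bond at a carbon that is not stereogenic, so C3 is unaffected.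

Step 11
Reactants: 14 1-{[(2R,3E)-2-{5-bromo-2-methoxy-4-[(triisopropylsilyl)oxy]phenyl}pent-3-en-1-yl]oxy}-3-[(tert-butyldimethylsilyl)oxy]-2-iodo-5-methoxybenzene
Product: 16 (2R)-2-{5-bromo-2-methoxy-4-[(triisopropylsilyl)oxy]phenyl}-3-{3-[(tert-butyldimethylsilyl)oxy]-2-iodo-5-methoxyphenoxy}propanal, via vicinal diol 15 (not isolated)
Conditions: OsO4 (2 mol%), NMO, acetone/H2O, rt; then NaIO4, pH 7 buffer, 0 °C; crude aldehyde used at once
Reagents that add atoms: N-methylmorpholine N-oxide, C[N+]1([O-])CCOCC1; water, O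
Why: Upjohn dihydroxylation of the only alkene followed by periodate glycol cleavage (Lemieux–Johnson type) gives the aldehyde under near-neutral conditions that spare the electron-rich arenes and avoid enolisation or β-elimination at the α-aryl centre.

Step 12
Reactants: 16 (2R)-2-{5-bromo-2-methoxy-4-[(triisopropylsilyl)oxy]phenyl}-3-{3-[(tert-butyldimethylsilyl)oxy]-2-iodo-5-methoxyphenoxy}propanal
Product: 17 (3R,4R)-3-{5-bromo-2-methoxy-4-[(triisopropylsilyl)oxy]phenyl}-5-[(tert-butyldimethylsilyl)oxy]-7-methoxychroman-4-ol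
Conditions: CrCl2 (8 equiv), NiCl2 (5 mol%), degassed DMF, rt
Reagents that add atoms: none
Why: In this intramolecular Nozaki–Hiyama–Kishi reaction zerovalent nickel inserts into the C–I bond (not C–Br) and the aryl group passes to trivalent chromium and adds to the aldehyde under non-basic conditions to close ring C; attack anti to the pseudo-equatorial C3 aryl group (Felkin–Anh sense) together with peri strain from the 5-silyloxy group, which keeps the new C–O bond pseudo-axial, gives the 3,4-cis (4R) alcohol.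

Step 13
Reactants: 17 (3R,4R)-3-{5-bromo-2-methoxy-4-[(triisopropylsilyl)oxy]phenyl}-5-[(tert-butyldimethylsilyl)oxy]-7-methoxychroman-4-ol
Product: 18 (3R,4R)-5-[(tert-butyldimethylsilyl)oxy]-7-methoxy-3-{2-methoxy-5-(3-methylbut-2-en-1-yl)-4-[(triisopropylsilyl)oxy]phenyl}chroman-4-ol
Conditions: Bu3SnCH2CH=CMe2 (2 equiv), Pd(PPh3)4 (10 mol%), DMF, 95 °C
Reagents that add atoms: tributyl(3-methylbut-2-en-1-yl)stannane, CCCC[Sn](CCCC)(CCCC)CC=C(C)C
Why: Stille cross-coupling of the remaining aryl bromide (oxidative addition to zerovalent palladium, transmetalation, reductive elimination) installs the linear prenyl group under neutral conditions without touching either stereocentre.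

Step 14
Reactants: 18 (3R,4R)-5-[(tert-butyldimethylsilyl)oxy]-7-methoxy-3-{2-methoxy-5-(3-methylbut-2-en-1-yl)-4-[(triisopropylsilyl)oxy]phenyl}chroman-4-ol
Product: 19 (3R,4R)-3-[4-hydroxy-2-methoxy-5-(3-methylbut-2-en-1-yl)phenyl]-7-methoxychromane-4,5-diol
Conditions: Bu4NF (2.5 equiv), AcOH (2.5 equiv), THF, 0 °C; pH 7 work-up
Reagents that add atoms: none
Why: Buffered fluoride desilylation cleaves both aryl silyl ethers and frees the two phenols without acid, which the ionisable benzylic 4-hydroxyl would not survive.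

## Compound list

1 | resorcinol | Oc1cccc(O)c1 | starting material
2 | 3-[(triisopropylsilyl)oxy]phenol | CC(C)[Si](Oc1cccc(O)c1)(C(C)C)C(C)C | intermediate
3 | 4-bromo-3-[(triisopropylsilyl)oxy]phenol | CC(C)[Si](Oc1cc(O)ccc1Br)(C(C)C)C(C)C | intermediate
4 | methyl (R)-lactate | C[C@@H](O)C(=O)OC | starting material
5 | methyl (2S)-2-{4-bromo-3-[(triisopropylsilyl)oxy]phenoxy}propanoate | C[C@H](Oc1ccc(Br)c(O[Si](C(C)C)(C(C)C)C(C)C)c1)C(=O)OC | intermediate
6 | (2S)-2-{4-bromo-3-[(triisopropylsilyl)oxy]phenoxy}propanal | C[C@H](Oc1ccc(Br)c(O[Si](C(C)C)(C(C)C)C(C)C)c1)C=O | intermediate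
7 | ethyl (2E,4S)-4-{4-bromo-3-[(triisopropylsilyl)oxy]phenoxy}pent-2-enoate | C[C@H](Oc1ccc(Br)c(O[Si](C(C)C)(C(C)C)C(C)C)c1)/C=C/C(=O)OCC | intermediate
8 | (2E,4S)-4-{4-bromo-3-[(triisopropylsilyl)oxy]phenoxy}pent-2-en-1-ol | C[C@H](Oc1ccc(Br)c(O[Si](C(C)C)(C(C)C)C(C)C)c1)/C=C/CO | intermediate
9 | 4-bromo-2-[(2R,3E)-1-hydroxypent-3-en-2-yl]-5-[(triisopropylsilyl)oxy]phenol | OC[C@H](/C=C/C)c1cc(Br)c(O[Si](C(C)C)(C(C)C)C(C)C)cc1O | intermediate
10 | (2R,3E)-2-{5-bromo-2-methoxy-4-[(triisopropylsilyl)oxy]phenyl}pent-3-en-1-ol | OC[C@H](/C=C/C)c1cc(Br)c(O[Si](C(C)C)(C(C)C)C(C)C)cc1OC | intermediate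
11 | 5-methoxyresorcinol | COc1cc(O)cc(O)c1 | starting material
12 | 2-iodo-5-methoxybenzene-1,3-diol | COc1cc(O)c(I)c(O)c1 | intermediate
13 | 3-[(tert-butyldimethylsilyl)oxy]-2-iodo-5-methoxyphenol | COc1cc(O)c(I)c(O[Si](C)(C)C(C)(C)C)c1 | intermediate
14 | 1-{[(2R,3E)-2-{5-bromo-2-methoxy-4-[(triisopropylsilyl)oxy]phenyl}pent-3-en-1-yl]oxy}-3-[(tert-butyldimethylsilyl)oxy]-2-iodo-5-methoxybenzene | COc1cc(OC[C@H](/C=C/C)c2cc(Br)c(O[Si](C(C)C)(C(C)C)C(C)C)cc2OC)c(I)c(O[Si](C)(C)C(C)(C)C)c1 | intermediate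
15 | (2R)-2-{5-bromo-2-methoxy-4-[(triisopropylsilyl)oxy]phenyl}-1-{3-[(tert-butyldimethylsilyl)oxy]-2-iodo-5-methoxyphenoxy}pentane-3,4-diol (mixture of diol diastereomers) | COc1cc(OC[C@H](C(O)C(C)O)c2cc(Br)c(O[Si](C(C)C)(C(C)C)C(C)C)cc2OC)c(I)c(O[Si](C)(C)C(C)(C)C)c1 | intermediate
16 | (2R)-2-{5-bromo-2-methoxy-4-[(triisopropylsilyl)oxy]phenyl}-3-{3-[(tert-butyldimethylsilyl)oxy]-2-iodo-5-methoxyphenoxy}propanal | COc1cc(OC[C@H](C=O)c2cc(Br)c(O[Si](C(C)C)(C(C)C)C(C)C)cc2OC)c(I)c(O[Si](C)(C)C(C)(C)C)c1 | intermediate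
17 | (3R,4R)-3-{5-bromo-2-methoxy-4-[(triisopropylsilyl)oxy]phenyl}-5-[(tert-butyldimethylsilyl)oxy]-7-methoxychroman-4-ol | COc1cc(O[Si](C)(C)C(C)(C)C)c2c(c1)OC[C@@H](c1cc(Br)c(O[Si](C(C)C)(C(C)C)C(C)C)cc1OC)[C@H]2O | intermediate
18 | (3R,4R)-5-[(tert-butyldimethylsilyl)oxy]-7-methoxy-3-{2-methoxy-5-(3-methylbut-2-en-1-yl)-4-[(triisopropylsilyl)oxy]phenyl}chroman-4-ol | COc1cc(O[Si](C)(C)C(C)(C)C)c2c(c1)OC[C@@H](c1cc(CC=C(C)C)c(O[Si](C(C)C)(C(C)C)C(C)C)cc1OC)[C@H]2O | intermediate
19 | (3R,4R)-3-[4-hydroxy-2-methoxy-5-(3-methylbut-2-en-1-yl)phenyl]-7-methoxychromane-4,5-diol | COc1cc(O)c2c(c1)OC[C@@H](c1cc(CC=C(C)C)c(O)cc1OC)[C@H]2O | target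

## Step count and risks

Total step count: 14. Longest linear sequence: 12 steps (steps 1–7 and 10–14, from resorcinol); steps 8 and 9 form the ring A branch.

Steps most likely to fail:

Step 6 (Claisen rearrangement). The free primary hydroxyl may bind the europium catalyst, and any ionisation or a (Z)/boat pathway would erode the chirality transfer. The fallback changes the order in which the fragments are joined, so that no free hydroxyl is present during the rearrangement. It sets out from 8, which is coupled first with 13 under Mitsunobu conditions (PPh3, DIAD, THF) to give the bis(aryl) ether F1. Its Claisen rearrangement (Eu(fod)3, CHCl3, 60 °C, or PhNEt2, 160 °C) gives the phenol F2; the secondary allylic C–O bond to ring B rearranges much faster than the primary one to ring A. O-Methylation (MeI, K2CO3, acetone) brings the sequence back to the route at 14.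

Step 12 (Nozaki–Hiyama–Kishi ring closure). The doubly ortho-substituted aryl iodide may insert slowly, aldehyde 16 is fragile, and the cis preference could be modest. The fallback closes ring C at the ketone level and sets C4 by hydride delivery. It sets out from 16, which is oxidised under Pinnick conditions (NaClO2, NaH2PO4, 2-methyl-2-butene, t-BuOH/H2O) to the carboxylic acid F3. Iodine–lithium exchange on its lithium salt (n-BuLi, 2.1 equiv, THF, −100 °C) gives a Parham-type cyclisation to the isoflavanone F4, quenched cold with dilute acid so that C3 is not equilibrated. Reduction with LiBH(s-Bu)3 (THF, −78 °C) from the equatorial direction gives the axial, 3,4-cis alcohol and rejoins the route at 17.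

Step 13 (Stille prenylation). The bromide is electron-rich and sits next to a bulky silyl ether, and prenylstannanes can transmetalate slowly or deliver some branched isomer. The fallback builds the prenyl group in two stages. It sets out from 17, which is coupled with the more reactive allyltributylstannane (Pd(PPh3)4, DMF, 90 °C) to give the allylarene F5. Cross-metathesis with 2-methyl-2-butene (second-generation Grubbs catalyst, CH2Cl2, 40 °C) converts allyl into prenyl and rejoins the route at 18.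

## Further compounds

F1 | step 6 | 1-{[(2E,4S)-4-{4-bromo-3-[(triisopropylsilyl)oxy]phenoxy}pent-2-en-1-yl]oxy}-3-[(tert-butyldimethylsilyl)oxy]-2-iodo-5-methoxybenzene | COc1cc(OC/C=C/[C@H](C)Oc2ccc(Br)c(O[Si](C(C)C)(C(C)C)C(C)C)c2)c(I)c(O[Si](C)(C)C(C)(C)C)c1
F2 | step 6 | 4-bromo-2-[(2R,3E)-1-{3-[(tert-butyldimethylsilyl)oxy]-2-iodo-5-methoxyphenoxy}pent-3-en-2-yl]-5-[(triisopropylsilyl)oxy]phenol | COc1cc(OC[C@H](/C=C/C)c2cc(Br)c(O[Si](C(C)C)(C(C)C)C(C)C)cc2O)c(I)c(O[Si](C)(C)C(C)(C)C)c1
F3 | step 12 | (2R)-2-{5-bromo-2-methoxy-4-[(triisopropylsilyl)oxy]phenyl}-3-{3-[(tert-butyldimethylsilyl)oxy]-2-iodo-5-methoxyphenoxy}propanoic acid | COc1cc(OC[C@H](C(=O)O)c2cc(Br)c(O[Si](C(C)C)(C(C)C)C(C)C)cc2OC)c(I)c(O[Si](C)(C)C(C)(C)C)c1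
F4 | step 12 | (3R)-3-{5-bromo-2-methoxy-4-[(triisopropylsilyl)oxy]phenyl}-5-[(tert-butyldimethylsilyl)oxy]-7-methoxychroman-4-one | COc1cc(O[Si](C)(C)C(C)(C)C)c2c(c1)OC[C@@H](c1cc(Br)c(O[Si](C(C)C)(C(C)C)C(C)C)cc1OC)C2=O
F5 | step 13 | (3R,4R)-5-[(tert-butyldimethylsilyl)oxy]-7-methoxy-3-{2-methoxy-5-(prop-2-en-1-yl)-4-[(triisopropylsilyl)oxy]phenyl}chroman-4-ol | COc1cc(O[Si](C)(C)C(C)(C)C)c2c(c1)OC[C@@H](c1cc(CC=C)c(O[Si](C(C)C)(C(C)C)C(C)C)cc1OC)[C@H]2O
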